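The trap in this flask is to take the ratio of target made in the amber run and the violet run, a step of a factor 3.00 in coupling partner, straight for the order asked, although by 5.0 min the amber run has used more substrate.

| setting | violet | green | amber | blue |
|---|---|---|---|---|
| substrate | 0.0500 M | 0.0500 M | 0.0500 M | 0.0500 M |
| coupling partner | 0.0400 M | 0.0400 M | 0.120 M | 0.0400 M |
| free catalyst | 0.00250 M | 0.00250 M | 0.00250 M | 0.00250 M |
| target |  | 0.0250 M |  |  |
| time |  |  |  | 180 min |

| violet run: time / min | violet run: [target] / M | green run: time / min | green run: [target] / M | amber run: time / min | amber run: [target] / M |
|---|---|---|---|---|---|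
| 1.7 | 0.0037 | 1.7 | 0.0291 | 1.7 | 0.0067 |
| 5.0 | 0.0079 | 5.0 | 0.0334 | 5.0 | 0.0181 |
| 9.6 | 0.0140 | 9.6 | 0.0399 | 9.6 | 0.0282 |
| 15 | 0.0204 | 15 | 0.0443 | 15 | 0.0350 |
| 22 | 0.0242 | 22 | 0.0493 | 22 | 0.0414 |
| 29 | 0.0280 | 29 | 0.0531 | 29 | 0.0455 |
| 37 | 0.0300 | 37 | 0.0549 | 37 | 0.0473 |
| 46 | 0.0327 | 46 | 0.0574 | 46 | 0.0483 |

(readings scatter by 5 × 10⁻⁴ M)

- apparent order in [coupling partner] of the starting rate, round the charge of the violet run (the rate where two percent of its substrate have turned into target)
- target in the blue run at 180 min, as a share of the substrate charged
- which of these the readings show (the product kills the catalyst / the two partners rest in a complex / the product speeds the reaction / the substrate kills the catalyst / nothing beyond the main steps / the product decays)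

- Overall: substrate + coupling partner -> target, with free catalyst as catalyst.
- Constant volume, constant temperature.
- The analysis sees a species whether free or bound.
- An order is taken over about fifteen percent of the charge, up and down.

We carry one quantity, the rate ratio: target made in a flask over target made in the violet run in the same minutes, a ratio of mean rates in which time drops out. For the amber run at 5.0 min it is 2.29.

Now turn the question round. If the rate followed c(substrate) times c(coupling partner), with catalyst charged alike, the violet reading at 5.0 min gives a rate constant times time of 4.80 M⁻¹, and the amber reading at that time would have to be about 0.0203 M, a rate ratio of 2.57, not 3.00. It stands at 0.0181 M, lower by 0.00223 M, and that gap is about 1.86 standard deviations of the comparison, so this reading shows little. Reckoned the same way, the amber reading gives 4.08 M⁻¹, and the ratio of the two makes an order of 0.852 across the step, which we commit to for the order round the violet charge.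

For the green run, counting target beyond the added charge, the rate ratio at 5.0 min is 1.06, with a scatter of about 0.0895, so the readings show no effect of added target. At 15 min the violet reading gives 18.9 M⁻¹, so the amber reading would have to be about 0.0413 M; it stands at 0.0350 M, lower by 0.00627 M, about 8.09 standard deviations of the comparison. Among the choices we take the two partners resting in a complex, which this shortfall suggests and does not prove.

The blue run has the violet charge, and coupling partner is the limiting reagent, which puts the ceiling at 80.0 % of the substrate. The violet run has reached 65.4 % at 46 min, and we expect the blue run to stand just under the ceiling at 180 min.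

The forecast gives 0.7 (0.5 to 0.95), 78.5 % (76 % to 80 %) and nothing beyond the main steps, holding that “the usual catalyst-cycle rate law covers it”, so on the order and the choice our reckoning differs from it.

The flask gives an order of 0.83, 79.1 % in the blue run, and the two partners rest in a complex.

    2 free catalyst ⇌ catalyst dimer, settled at all times (5000 M⁻¹)
    catalyst dimer + substrate + coupling partner → target + catalyst dimer (2004 M⁻² min⁻¹)
    substrate + coupling partner ⇌ idle substrate-reagent adduct, settled at all times (12.80 M⁻¹)

A fit in which the product kills the catalyst leaves a root mean square residual of 4.0 in units of the scatter. Held across the whole step, the order 0.83 gives a rate ratio of 2.50, more than our 2.29 and more than the 2.14 between the amber and violet rates where two percent of the violet substrate have turned. In the green run, with 0.0250 M of target added, that same ratio of rates to the violet run is 1.00.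

The data were generated by integration with made-up constants, noise included.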